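**Assumptions**
- The target has no stereocentre: the quaternary C of the 1,1-dimethylallyl group carries two identical methyls, so "single enantiomer" does not apply.
- Bromination of 2,4,5-trimethoxyphenol under ortho-directed conditions is assumed to go at C6, the position next to the OH.
- 3-Bromo-1-(triisopropylsilyl)indole is assumed to be purchasable. If not, it is made from indole by N-silylation with TIPSCl/NaH and then NBS.

**Retrosynthesis**
1. Asterriquinol I ⇐ removal of TBS (aryl O) and TIPS (indole N) ⇐ Suzuki coupling of an aryl bromide with a 1-TIPS-indol-3-yl boronate. This sets the indole next to the phenol.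
2. The 2-(1,1-dimethylallyl) group is placed late on a 3-aryl-indole by Danishefsky-type chloroindolenine/prenyl-9-BBN allylboration. This is the proposed new step and forms the quaternary C–C bond.
3. The 3-aryl-indole comes from Kita-type conjugate arylation/aromatisation of a quinone monoketal with indole. The monoketal comes from 6-bromo-2,4,5-trimethoxyphenol, which comes from 2,4,5-trimethoxybenzaldehyde (Dakin-type oxidation).
4. No rings are formed in the route. The central benzene and both indoles are pre-existing. The bonds are made in this order: arene–indole (A), indole C2–quaternary C, arene–indole (B).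

---

**Step 1**
Reactants: 1, 2,4,5-trimethoxybenzaldehyde
Product: 2, 2,4,5-trimethoxyphenol
Conditions: (i) mCPBA, CH2Cl2, 0 °C→rt; (ii) K2CO3, MeOH, rt
Reagents that add atoms: mCPBA, OOC(=O)c1cccc(Cl)c1 (supplies the phenol oxygen)
Why: Baeyer–Villiger (Dakin-type) oxidation of the electron-rich aldehyde gives the aryl formate, which methanolysis cleaves to the phenol; no stereocentre is involved.

**Step 2**
Reactants: 2
Product: 3, 2-bromo-3,4,6-trimethoxyphenol
Conditions: NBS, i-Pr2NH (10 mol %), CH2Cl2, –78 °C
Reagents that add atoms: NBS, BrN1C(=O)CCC1=O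
Why: Ortho-selective electrophilic bromination (amine-mediated, OH-directed) at the only position ortho to the OH; this bromide is the later handle for indole B.

**Step 3**
Reactants: 3
Product: 4, 6-bromo-2,4,4,5-tetramethoxycyclohexa-2,5-dien-1-one (quinone monoketal)
Conditions: PhI(OAc)2, MeOH, 0 °C
Reagents that add atoms: methanol, CO (adds the second C4 OMe); PhI(OAc)2, CC(=O)OI(OC(C)=O)c1ccccc1 (oxidant, leaves no atoms)
Why: Hypervalent-iodine oxidative dearomatisation of a p-methoxyphenol in MeOH (Kita-type) gives the monoketal, which is an umpoled arene electrophile.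

**Step 4**
Reactants: 4; 5, indole
Product: 6, 6-bromo-3-(1H-indol-3-yl)-2,4,5-trimethoxyphenol
Conditions: 5 (1.3 equiv), TMSOTf (20 mol %), CH2Cl2, –78→0 °C
Reagents that add atoms: none beyond reactant 5 (MeOH is lost)
Why: Lewis-acid-promoted conjugate addition of indole C3 to C3 of the α-methoxy enone arm (the only β-C–H), then loss of MeOH and tautomerisation (Kita-type arylation/aromatisation) gives the biaryl. This puts the aryl bond between two OMe groups, which is the position of indole A, and regenerates the phenol OH that ends up next to indole B.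

**Step 5**
Reactants: 6
Product: 7, tert-butyldimethylsilyl ether of 6 (aryl OTBS, indole N–H free)
Conditions: TBSCl, imidazole, DMF, 50 °C
Reagents that add atoms: TBSCl, CC(C)(C)[Si](C)(C)Cl
Why: Silylation masks the acidic, oxidisable phenol so it survives the chlorination/allylborane step and the Suzuki coupling; the indole N–H is unreactive under these conditions.

**Step 6**
Reactants: 7
Product: 8, 3-[2-(2-methylbut-3-en-2-yl)-1H-indol-3-yl] analogue of 7 (OTBS, Br retained)
Conditions: (i) t-BuOCl, Et3N, THF, –78 °C; (ii) prenyl-9-BBN, –78 °C→rt; (iii) DBU, THF, 50 °C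
Reagents that add atoms: prenyl-9-BBN, CC(C)=CCB1C2CCCC1CCC2 (delivers the C5 unit)
Why: Proposed new method: t-BuOCl chlorinates C3 of the 3-aryl-indole to give a 3-aryl-3-chloro-3H-indole. Prenyl-9-BBN then adds to C2=N through a six-membered chair by its γ-carbon (allylboration with allylic transposition), which forms the quaternary 1,1-dimethylallyl centre. The resulting 3-chloroindoline loses HCl, helped by the electron-rich aryl stabilising the C3 cation, and rearomatises to the 2,3-disubstituted indole. The closest known reaction is Danishefsky's C2 reverse-prenylation of 3-alkylindoles and tryptophans. What is new is its use on a 3-aryl-indole whose aryl group is fully substituted, 2,6-dioxygenated and tetra-ortho-hindered, where the arene is inert to t-BuOCl and the biaryl axis must tolerate a quaternary neighbour. No stereocentre is created.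

**Step 7**
Reactants: 9, 3-bromo-1-(triisopropylsilyl)indole
Product: 10, 1-(triisopropylsilyl)indol-3-yl pinacol boronate
Conditions: B2pin2, Pd(dppf)Cl2 (5 mol %), KOAc, dioxane, 80 °C
Reagents that add atoms: B2pin2, CC1(C)OB(OC1(C)C)B1OC(C)(C)C(C)(C)O1
Why: Miyaura borylation; the bulky N-TIPS group suppresses protodeboronation and N-coordination.

**Step 8**
Reactants: 8; 10
Product: 11, fully protected bis-indolyl arene (OTBS, N-TIPS on indole B, N–H on indole A)
Conditions: 10 (1.5 equiv), Pd2(dba)3 (3 mol %), SPhos (12 mol %), K3PO4, toluene/H2O 10:1, 90 °C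
Reagents that add atoms: none (the indolyl group comes from reactant 10)
Why: Suzuki–Miyaura coupling with a Buchwald ligand handles the di-ortho-substituted aryl bromide; the vinyl group, OTBS and free N–H survive.

**Step 9**
Reactants: 11
Product: 12, asterriquinol I
Conditions: TBAF, THF, 0 °C→rt; then aq. NH4Cl
Reagents that add atoms: none
Why: Fluoride removes both the aryl TBS and the indole N-TIPS group in one step, releasing the phenol and N–H without affecting OMe, indole or vinyl groups.

---

**Compound list**
1 | 2,4,5-trimethoxybenzaldehyde | O=Cc1cc(OC)c(OC)cc1OC | starting material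
2 | 2,4,5-trimethoxyphenol | Oc1cc(OC)c(OC)cc1OC | intermediate
3 | 2-bromo-3,4,6-trimethoxyphenol | Oc1c(Br)c(OC)c(OC)cc1OC | intermediate
4 | 6-bromo-2,4,4,5-tetramethoxycyclohexa-2,5-dien-1-one | O=C1C(Br)=C(OC)C(OC)(OC)C=C1OC | intermediate
5 | indole | c1ccc2[nH]ccc2c1 | starting material
6 | 6-bromo-3-(1H-indol-3-yl)-2,4,5-trimethoxyphenol | Oc1c(OC)c(-c2c[nH]c3ccccc23)c(OC)c(OC)c1Br | intermediate
7 | TBS ether of 6 | CC(C)(C)[Si](C)(C)Oc1c(OC)c(-c2c[nH]c3ccccc23)c(OC)c(OC)c1Br | intermediate
8 | 2-reverse-prenylated 7 | CC(C)(C)[Si](C)(C)Oc1c(OC)c(-c2c(C(C)(C)C=C)[nH]c3ccccc23)c(OC)c(OC)c1Br | intermediate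
9 | 3-bromo-1-(triisopropylsilyl)indole | CC(C)[Si](C(C)C)(C(C)C)n1cc(Br)c2ccccc21 | starting material
10 | 1-(triisopropylsilyl)indol-3-yl-Bpin | CC(C)[Si](C(C)C)(C(C)C)n1cc(B2OC(C)(C)C(C)(C)O2)c2ccccc21 | intermediate
11 | protected bis-indolyl arene | CC(C)(C)[Si](C)(C)Oc1c(OC)c(-c2c(C(C)(C)C=C)[nH]c3ccccc23)c(OC)c(OC)c1-c1cn([Si](C(C)C)(C(C)C)C(C)C)c2ccccc12 | intermediate
12 | asterriquinol I | C=CC(C)(C)c1[nH]c2ccccc2c1-c1c(OC)c(O)c(-c2c[nH]c3ccccc23)c(OC)c1OC | target

**Step count:** 9 steps in total; the longest linear sequence is 8 steps (Steps 1, 2, 3, 4, 5, 6, 8, 9).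

**Three steps most likely to fail**
1. **Step 6 (proposed new step).** The hindered 3-aryl-3-chloroindolenine may not form, or allylboration may be too slow. Fallback using known chemistry: build the 2-tert-alkyl-3-arylindole instead by Larock heteroannulation. Couple the aryl iodide (from the TBS ether of 3, iodinated at C3) with 3,3-dimethylpent-4-en-1-yne by Sonogashira coupling, then anneal with 2-iodoaniline; the bulky tertiary group ends up at C2.
2. **Step 4.** The Kita-type addition may give poor regioselectivity, indole oligomerisation or addition to the wrong enone arm. Fallback: cross-couple instead. Protect 3 as its TBS ether, iodinate at C3 with NIS, and do a chemoselective Suzuki coupling at C–I with 1-Boc-indol-3-yl-Bpin. Remove the N-Boc group with NaOMe/MeOH, then continue with Step 6.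
3. **Step 8.** The di-ortho-substituted aryl bromide may couple poorly, or the boronate may protodeboronate. Fallback: a Negishi coupling. Generate 1-TIPS-indol-3-ylzinc chloride from 9 by t-BuLi exchange and ZnCl2, and couple with Pd-PEPPSI-IPent.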